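## Retrosynthetic overview

1. The target comes from its C3 silyl ether; the C8 isobutyrate is installed on the ring alcohol by Mitsunobu esterification with inversion.
2. Key disconnection C7–C8: a 3-(bromomethyl)butenolide bearing a tethered aldehyde is closed by an intramolecular chromium Barbier allylation. This one step forms the ten-membered ring, unveils the α-methylene lactone and sets C7 and C8 (the usual plan is an intermolecular Barbier reaction followed by ring-closing metathesis).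
3. The open chain carries the oxirane (reagent-controlled Shi epoxidation of the E-olefin) and the butenolide (Pd carbonylation of a Z-iodo allylic alcohol).
4. The chain is built from but-3-yn-1-ol, oxirane, methyl propiolate and a propargyl silyl ether: Negishi carboalumination (E-olefin), two catalytic asymmetric alkynylations (C3, C6) and a cuprate syn-addition (Z-olefin).
5. Ring order: butenolide, then oxirane, then the ten-membered carbocycle.

Assumption: germacrane numbering is used for positions (ring C1–C10; C11 lactone α-carbon, C12 carbonyl, C13 methylene; C14 on C10; C15 on C4).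
Assumption: (R,R)-ProPhenol is taken to deliver the acetylide to the Re face of an aldehyde and (S,S)-ProPhenol to the Si face; if the sense is the reverse, the two antipodes are exchanged.
Assumption: the facial course of step 17 is predicted from the chair model and is not experimentally established; the fallback for step 18 covers the opposite outcome.

## Route

Step 1
Reactants: 1 but-3-yn-1-ol
Product: 2 1-[(but-3-yn-1-yloxy)methyl]-4-methoxybenzene
Conditions: NaH, 4-methoxybenzyl chloride, Bu4NI (cat.), THF/DMF, 0 °C → rt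
Reagents that add atoms: 4-methoxybenzyl chloride, COc1ccc(CCl)cc1
Why: Williamson etherification; the PMB ether is the one group that can later be removed oxidatively in the presence of the allylic bromide, the silyl ether and the oxirane.

Step 2
Reactants: 2 1-[(but-3-yn-1-yloxy)methyl]-4-methoxybenzene; 3 oxirane
Product: 6 (E)-6-[(4-methoxybenzyl)oxy]-4-methylhex-3-en-1-ol, via alkenyldimethylalane 4 (not isolated), via lithium alkenylalanate 5 (not isolated)
Conditions: Me3Al, Cp2ZrCl2 (25 mol %), ClCH2CH2Cl, rt; excess Me3Al removed in vacuo; n-BuLi, hexane/THF, −78 → 0 °C; oxirane, −30 °C → rt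
Reagents that add atoms: trimethylaluminium, C[Al](C)C
Why: Negishi zirconium-catalysed carboalumination adds Me and Al syn across the terminal alkyne (Me to the internal carbon), and the lithium alanate opens oxirane with retention, giving the E-trisubstituted C1=C10 olefin.

Step 3
Reactants: 6 (E)-6-[(4-methoxybenzyl)oxy]-4-methylhex-3-en-1-ol
Product: 7 (E)-6-[(4-methoxybenzyl)oxy]-4-methylhex-3-enal
Conditions: Dess–Martin periodinane, NaHCO3, CH2Cl2, 0 °C; used crude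
Reagents that add atoms: none
Why: Buffered Dess–Martin oxidation gives the β,γ-unsaturated aldehyde without moving the olefin into conjugation.

Step 4
Reactants: 7 (E)-6-[(4-methoxybenzyl)oxy]-4-methylhex-3-enal; 8 methyl prop-2-ynoate
Product: 10 methyl (4S,6E)-4-hydroxy-9-[(4-methoxybenzyl)oxy]-7-methylnon-6-en-2-ynoate, via alkynyl(methyl)zinc 9 (not isolated)
Conditions: (R,R)-ProPhenol [2,6-bis{[(R)-2-(hydroxydiphenylmethyl)pyrrolidin-1-yl]methyl}-4-methylphenol] (20 mol %), Me2Zn, Ph3PO (40 mol %), toluene, 4 °C; slow addition of 7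
Reagents that add atoms: none
Why: Zinc–ProPhenol catalysed asymmetric alkynylation of the aldehyde (Trost type); the dinuclear zinc complex delivers the acetylide to the Re face and sets C3 as S.

Step 5
Reactants: 10 methyl (4S,6E)-4-hydroxy-9-[(4-methoxybenzyl)oxy]-7-methylnon-6-en-2-ynoate
Product: 11 methyl (4S,6E)-4-[(tert-butyldimethylsilyl)oxy]-9-[(4-methoxybenzyl)oxy]-7-methylnon-6-en-2-ynoate
Conditions: TBSCl, imidazole, DMF, rt
Reagents that add atoms: tert-butyldimethylsilyl chloride, CC(C)(C)[Si](C)(C)Cl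
Why: Standard silylation of the secondary alcohol; it blocks O3 so that the Z-enoate of step 6 cannot lactonise.

Step 6
Reactants: 11 methyl (4S,6E)-4-[(tert-butyldimethylsilyl)oxy]-9-[(4-methoxybenzyl)oxy]-7-methylnon-6-en-2-ynoate
Product: 12 methyl (2Z,4S,6E)-4-[(tert-butyldimethylsilyl)oxy]-9-[(4-methoxybenzyl)oxy]-3,7-dimethylnona-2,6-dienoate
Conditions: Me2CuLi, THF, −78 °C; MeOH/aq. NH4Cl quench at −78 °C
Reagents that add atoms: lithium dimethylcuprate, [Li+].C[Cu-]C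
Why: Gilman cuprate conjugate addition to the ynoate is a syn carbocupration and protonation at −78 °C keeps that geometry, so C15 ends cis to H5 and the Z-configured C4=C5 olefin results.

Step 7
Reactants: 12 methyl (2Z,4S,6E)-4-[(tert-butyldimethylsilyl)oxy]-9-[(4-methoxybenzyl)oxy]-3,7-dimethylnona-2,6-dienoate
Product: 13 (2Z,4S,6E)-4-[(tert-butyldimethylsilyl)oxy]-9-[(4-methoxybenzyl)oxy]-3,7-dimethylnona-2,6-dien-1-ol
Conditions: i-Bu2AlH, CH2Cl2, −78 °C
Reagents that add atoms: none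
Why: Hydride 1,2-reduction of the enoate to the allylic alcohol; olefin geometry and C3 are untouched.

Step 8
Reactants: 13 (2Z,4S,6E)-4-[(tert-butyldimethylsilyl)oxy]-9-[(4-methoxybenzyl)oxy]-3,7-dimethylnona-2,6-dien-1-ol
Product: 14 (2Z,4S,6E)-4-[(tert-butyldimethylsilyl)oxy]-9-[(4-methoxybenzyl)oxy]-3,7-dimethylnona-2,6-dienal
Conditions: Dess–Martin periodinane, NaHCO3, CH2Cl2, 0 °C
Reagents that add atoms: none
Why: Buffered Dess–Martin oxidation gives the Z-enal without Z/E isomerisation.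

Step 9
Reactants: 14 (2Z,4S,6E)-4-[(tert-butyldimethylsilyl)oxy]-9-[(4-methoxybenzyl)oxy]-3,7-dimethylnona-2,6-dienal; 15 tert-butyldimethyl(prop-2-yn-1-yloxy)silane
Product: 17 (4R,5Z,7S,9E)-1,7-bis[(tert-butyldimethylsilyl)oxy]-12-[(4-methoxybenzyl)oxy]-6,10-dimethyldodeca-5,9-dien-2-yn-4-ol, via alkynyl(methyl)zinc 16 (not isolated)
Conditions: (S,S)-ProPhenol (20 mol %), Me2Zn, Ph3PO (40 mol %), toluene, 4 °C
Reagents that add atoms: none
Why: The same zinc–ProPhenol alkynylation, for which enals are the best substrates; the antipodal ligand delivers the acetylide to the Si face and sets C6 as R under reagent control.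

Step 10
Reactants: 17 (4R,5Z,7S,9E)-1,7-bis[(tert-butyldimethylsilyl)oxy]-12-[(4-methoxybenzyl)oxy]-6,10-dimethyldodeca-5,9-dien-2-yn-4-ol
Product: 19 (2Z,4R,5Z,7S,9E)-1,7-bis[(tert-butyldimethylsilyl)oxy]-2-iodo-12-[(4-methoxybenzyl)oxy]-6,10-dimethyldodeca-2,5,9-trien-4-ol, via cyclic sodium vinylalanate 18 (not isolated)
Conditions: NaAlH2(OCH2CH2OMe)2, THF, 0 °C; then I2, THF, −78 °C
Reagents that add atoms: iodine, [I][I]
Why: Alkoxide-directed anti-hydroalumination of the propargylic alcohol puts Al on the distal alkyne carbon C11, cis to C6, and iodinolysis with retention gives the Z-γ-iodo allylic alcohol.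

Step 11
Reactants: 19 (2Z,4R,5Z,7S,9E)-1,7-bis[(tert-butyldimethylsilyl)oxy]-2-iodo-12-[(4-methoxybenzyl)oxy]-6,10-dimethyldodeca-2,5,9-trien-4-ol
Product: 20 (5R)-3-{[(tert-butyldimethylsilyl)oxy]methyl}-5-[(1Z,3S,5E)-3-[(tert-butyldimethylsilyl)oxy]-8-[(4-methoxybenzyl)oxy]-2,6-dimethylocta-1,5-dien-1-yl]furan-2(5H)-one
Conditions: PdCl2(PPh3)2 (5 mol %), CO (1 atm), K2CO3, THF, rt
Reagents that add atoms: carbon monoxide, [C-]#[O+]
Why: Palladium-catalysed carbonylative lactonisation: oxidative addition of zerovalent palladium into the C–I bond, CO insertion and capture of the acyl–palladium by the cis hydroxyl close the butenolide without touching C6.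

Step 12
Reactants: 20 (5R)-3-{[(tert-butyldimethylsilyl)oxy]methyl}-5-[(1Z,3S,5E)-3-[(tert-butyldimethylsilyl)oxy]-8-[(4-methoxybenzyl)oxy]-2,6-dimethylocta-1,5-dien-1-yl]furan-2(5H)-one
Product: 21 (5R)-5-[(1Z,3S,5E)-3-[(tert-butyldimethylsilyl)oxy]-8-[(4-methoxybenzyl)oxy]-2,6-dimethylocta-1,5-dien-1-yl]-3-(hydroxymethyl)furan-2(5H)-one
Conditions: HF·pyridine, pyridine, THF, 0 °C
Reagents that add atoms: none
Why: Fluoride desilylation; the primary allylic silyl ether is cleaved much faster than the hindered secondary one at C3.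

Step 13
Reactants: 21 (5R)-5-[(1Z,3S,5E)-3-[(tert-butyldimethylsilyl)oxy]-8-[(4-methoxybenzyl)oxy]-2,6-dimethylocta-1,5-dien-1-yl]-3-(hydroxymethyl)furan-2(5H)-one
Product: 22 (5R)-5-[(1Z,3S)-3-[(tert-butyldimethylsilyl)oxy]-4-[(2S,3S)-3-{2-[(4-methoxybenzyl)oxy]ethyl}-3-methyloxiran-2-yl]-2-methylbut-1-en-1-yl]-3-(hydroxymethyl)furan-2(5H)-one
Conditions: 1,2:4,5-di-O-isopropylidene-β-L-erythro-2,3-hexodiulo-2,6-pyranose (the L-configured Shi ketone, 1 equiv), KHSO5 (as Oxone), NaHCO3, Bu4NHSO4 (cat.), MeCN/aq. Na2EDTA, 0 °C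
Reagents that add atoms: potassium peroxymonosulfate, [K+].[O-]S(=O)(=O)OO
Why: Shi asymmetric epoxidation: the dioxirane from the L-configured ketone attacks through a spiro transition state the olefin face opposite to that taken by the D-ketone, giving the 1S,10S oxirane, and it selects the electron-rich E-olefin over the Z-olefin flanked by two allylic C–O bonds and over the electron-poor butenolide.

Step 14
Reactants: 22 (5R)-5-[(1Z,3S)-3-[(tert-butyldimethylsilyl)oxy]-4-[(2S,3S)-3-{2-[(4-methoxybenzyl)oxy]ethyl}-3-methyloxiran-2-yl]-2-methylbut-1-en-1-yl]-3-(hydroxymethyl)furan-2(5H)-one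
Product: 23 (5R)-3-(bromomethyl)-5-[(1Z,3S)-3-[(tert-butyldimethylsilyl)oxy]-4-[(2S,3S)-3-{2-[(4-methoxybenzyl)oxy]ethyl}-3-methyloxiran-2-yl]-2-methylbut-1-en-1-yl]furan-2(5H)-one
Conditions: CBr4, PPh3, CH2Cl2, −20 → 0 °C
Reagents that add atoms: tetrabromomethane, BrC(Br)(Br)Br
Why: Appel bromination, an SN2 displacement at the primary allylic carbon under neutral conditions.

Step 15
Reactants: 23 (5R)-3-(bromomethyl)-5-[(1Z,3S)-3-[(tert-butyldimethylsilyl)oxy]-4-[(2S,3S)-3-{2-[(4-methoxybenzyl)oxy]ethyl}-3-methyloxiran-2-yl]-2-methylbut-1-en-1-yl]furan-2(5H)-one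
Product: 24 (5R)-3-(bromomethyl)-5-[(1Z,3S)-3-[(tert-butyldimethylsilyl)oxy]-4-[(2S,3S)-3-(2-hydroxyethyl)-3-methyloxiran-2-yl]-2-methylbut-1-en-1-yl]furan-2(5H)-one
Conditions: DDQ, CH2Cl2/pH 7 buffer, 0 °C
Reagents that add atoms: none
Why: Oxidative PMB cleavage (benzylic hydride abstraction by DDQ, then hydrolysis) is neutral, so the bromide, oxirane, butenolide and silyl ether survive.

Step 16
Reactants: 24 (5R)-3-(bromomethyl)-5-[(1Z,3S)-3-[(tert-butyldimethylsilyl)oxy]-4-[(2S,3S)-3-(2-hydroxyethyl)-3-methyloxiran-2-yl]-2-methylbut-1-en-1-yl]furan-2(5H)-one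
Product: 25 (5R)-3-(bromomethyl)-5-[(1Z,3S)-3-[(tert-butyldimethylsilyl)oxy]-2-methyl-4-[(2S,3S)-3-methyl-3-(2-oxoethyl)oxiran-2-yl]but-1-en-1-yl]furan-2(5H)-one
Conditions: Dess–Martin periodinane, NaHCO3, CH2Cl2, 0 °C; used at once
Reagents that add atoms: none
Why: Buffered Dess–Martin oxidation gives the β,γ-epoxy aldehyde without β-elimination of the oxirane.

Step 17
Reactants: 25 (5R)-3-(bromomethyl)-5-[(1Z,3S)-3-[(tert-butyldimethylsilyl)oxy]-2-methyl-4-[(2S,3S)-3-methyl-3-(2-oxoethyl)oxiran-2-yl]but-1-en-1-yl]furan-2(5H)-one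
Product: 27 (1S,3S,4Z,6R,7R,8S,10S)-3-[(tert-butyldimethylsilyl)oxy]-1,10-epoxy-8-hydroxygermacra-4,11(13)-dien-12,6-olide, via allylchromium dichloride 26 (not isolated)
Conditions: CrCl2 (8 equiv), THF, 0.002 M, syringe-pump addition of 25 over 12 h, rt; pH 7 work-up
Reagents that add atoms: none
Why: Intramolecular Nozaki–Hiyama (chromium Barbier) allylation at high dilution: the allylchromium reacts at C7 (SE2') through a chair transition state on the butenolide face opposite the C6 side chain, with the ring-locked C6 and the aldehyde chain both pseudo-equatorial, which closes the ten-membered ring, unveils the exocyclic methylene and sets C7 as R (trans to C6) and C8 as S.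

Step 18
Reactants: 27 (1S,3S,4Z,6R,7R,8S,10S)-3-[(tert-butyldimethylsilyl)oxy]-1,10-epoxy-8-hydroxygermacra-4,11(13)-dien-12,6-olide; 28 2-methylpropanoic acid
Product: 29 (1S,3S,4Z,6R,7R,8R,10S)-3-[(tert-butyldimethylsilyl)oxy]-1,10-epoxy-8-(2-methylpropanoyloxy)germacra-4,11(13)-dien-12,6-olide
Conditions: PPh3, DIAD, THF, 0 °C → rt
Reagents that add atoms: none
Why: Mitsunobu esterification: the carboxylate displaces the alkoxyphosphonium by SN2 with inversion, turning the 8S alcohol into the 8R isobutyrate in one step.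

Step 19
Reactants: 29 (1S,3S,4Z,6R,7R,8R,10S)-3-[(tert-butyldimethylsilyl)oxy]-1,10-epoxy-8-(2-methylpropanoyloxy)germacra-4,11(13)-dien-12,6-olide
Product: 30 (1S,3S,4Z,6R,7R,8R,10S)-1,10-epoxy-3-hydroxy-8-(2-methylpropanoyloxy)germacra-4,11(13)-dien-12,6-olide
Conditions: HF·pyridine, excess pyridine, THF, 0 °C
Reagents that add atoms: none
Why: Pyridine-buffered fluoride desilylation frees the C3 hydroxyl under conditions that the oxirane, the ester and the α-methylene lactone tolerate.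

## Compound list

1 | but-3-yn-1-ol | C#CCCO | starting material
2 | 1-[(but-3-yn-1-yloxy)methyl]-4-methoxybenzene | C#CCCOCc1ccc(OC)cc1 | intermediate
3 | oxirane | C1CO1 | starting material
4 | (E)-{4-[(4-methoxybenzyl)oxy]-2-methylbut-1-en-1-yl}dimethylalane | C[Al](C)/C=C(\C)CCOCc1ccc(OC)cc1 | intermediate
5 | lithium butyl{(E)-4-[(4-methoxybenzyl)oxy]-2-methylbut-1-en-1-yl}dimethylalanate | [Li+].CCCC[Al-](C)(C)/C=C(\C)CCOCc1ccc(OC)cc1 | intermediate
6 | (E)-6-[(4-methoxybenzyl)oxy]-4-methylhex-3-en-1-ol | OCC/C=C(\C)CCOCc1ccc(OC)cc1 | intermediate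
7 | (E)-6-[(4-methoxybenzyl)oxy]-4-methylhex-3-enal | O=CC/C=C(\C)CCOCc1ccc(OC)cc1 | intermediate
8 | methyl prop-2-ynoate (methyl propiolate) | C#CC(=O)OC | starting material
9 | methyl 3-(methylzincio)prop-2-ynoate | C[Zn]C#CC(=O)OC | intermediate
10 | methyl (4S,6E)-4-hydroxy-9-[(4-methoxybenzyl)oxy]-7-methylnon-6-en-2-ynoate | COC(=O)C#C[C@@H](O)C/C=C(\C)CCOCc1ccc(OC)cc1 | intermediate
11 | methyl (4S,6E)-4-[(tert-butyldimethylsilyl)oxy]-9-[(4-methoxybenzyl)oxy]-7-methylnon-6-en-2-ynoate | COC(=O)C#C[C@@H](O[Si](C)(C)C(C)(C)C)C/C=C(\C)CCOCc1ccc(OC)cc1 | intermediate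
12 | methyl (2Z,4S,6E)-4-[(tert-butyldimethylsilyl)oxy]-9-[(4-methoxybenzyl)oxy]-3,7-dimethylnona-2,6-dienoate | COC(=O)/C=C(/C)[C@@H](O[Si](C)(C)C(C)(C)C)C/C=C(\C)CCOCc1ccc(OC)cc1 | intermediate
13 | (2Z,4S,6E)-4-[(tert-butyldimethylsilyl)oxy]-9-[(4-methoxybenzyl)oxy]-3,7-dimethylnona-2,6-dien-1-ol | OC/C=C(/C)[C@@H](O[Si](C)(C)C(C)(C)C)C/C=C(\C)CCOCc1ccc(OC)cc1 | intermediate
14 | (2Z,4S,6E)-4-[(tert-butyldimethylsilyl)oxy]-9-[(4-methoxybenzyl)oxy]-3,7-dimethylnona-2,6-dienal | O=C/C=C(/C)[C@@H](O[Si](C)(C)C(C)(C)C)C/C=C(\C)CCOCc1ccc(OC)cc1 | intermediate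
15 | tert-butyldimethyl(prop-2-yn-1-yloxy)silane | C#CCO[Si](C)(C)C(C)(C)C | starting material
16 | {3-[(tert-butyldimethylsilyl)oxy]prop-1-yn-1-yl}(methyl)zinc | C[Zn]C#CCO[Si](C)(C)C(C)(C)C | intermediate
17 | (4R,5Z,7S,9E)-1,7-bis[(tert-butyldimethylsilyl)oxy]-12-[(4-methoxybenzyl)oxy]-6,10-dimethyldodeca-5,9-dien-2-yn-4-ol | CC(C)(C)[Si](C)(C)OCC#C[C@H](O)/C=C(/C)[C@@H](O[Si](C)(C)C(C)(C)C)C/C=C(\C)CCOCc1ccc(OC)cc1 | intermediate
18 | sodium (5R)-5-[(1Z,3S,5E)-3-[(tert-butyldimethylsilyl)oxy]-8-[(4-methoxybenzyl)oxy]-2,6-dimethylocta-1,5-dien-1-yl]-3-{[(tert-butyldimethylsilyl)oxy]methyl}-2,2-bis(2-methoxyethoxy)-2,5-dihydro-1,2-oxaaluminol-2-uide (cyclic vinylalanate; Al on O6 and C11) | [Na+].COCCO[Al-]1(OCCOC)O[C@H](/C=C(/C)[C@@H](O[Si](C)(C)C(C)(C)C)C/C=C(\C)CCOCc2ccc(OC)cc2)C=C1CO[Si](C)(C)C(C)(C)C | intermediate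
19 | (2Z,4R,5Z,7S,9E)-1,7-bis[(tert-butyldimethylsilyl)oxy]-2-iodo-12-[(4-methoxybenzyl)oxy]-6,10-dimethyldodeca-2,5,9-trien-4-ol | CC(C)(C)[Si](C)(C)OC/C(I)=C/[C@H](O)/C=C(/C)[C@@H](O[Si](C)(C)C(C)(C)C)C/C=C(\C)CCOCc1ccc(OC)cc1 | intermediate
20 | (5R)-3-{[(tert-butyldimethylsilyl)oxy]methyl}-5-[(1Z,3S,5E)-3-[(tert-butyldimethylsilyl)oxy]-8-[(4-methoxybenzyl)oxy]-2,6-dimethylocta-1,5-dien-1-yl]furan-2(5H)-one | CC(C)(C)[Si](C)(C)OCC1=C[C@@H](/C=C(/C)[C@@H](O[Si](C)(C)C(C)(C)C)C/C=C(\C)CCOCc2ccc(OC)cc2)OC1=O | intermediate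
21 | (5R)-5-[(1Z,3S,5E)-3-[(tert-butyldimethylsilyl)oxy]-8-[(4-methoxybenzyl)oxy]-2,6-dimethylocta-1,5-dien-1-yl]-3-(hydroxymethyl)furan-2(5H)-one | OCC1=C[C@@H](/C=C(/C)[C@@H](O[Si](C)(C)C(C)(C)C)C/C=C(\C)CCOCc2ccc(OC)cc2)OC1=O | intermediate
22 | (5R)-5-[(1Z,3S)-3-[(tert-butyldimethylsilyl)oxy]-4-[(2S,3S)-3-{2-[(4-methoxybenzyl)oxy]ethyl}-3-methyloxiran-2-yl]-2-methylbut-1-en-1-yl]-3-(hydroxymethyl)furan-2(5H)-one | OCC1=C[C@@H](/C=C(/C)[C@@H](O[Si](C)(C)C(C)(C)C)C[C@@H]2O[C@@]2(C)CCOCc2ccc(OC)cc2)OC1=O | intermediate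
23 | (5R)-3-(bromomethyl)-5-[(1Z,3S)-3-[(tert-butyldimethylsilyl)oxy]-4-[(2S,3S)-3-{2-[(4-methoxybenzyl)oxy]ethyl}-3-methyloxiran-2-yl]-2-methylbut-1-en-1-yl]furan-2(5H)-one | BrCC1=C[C@@H](/C=C(/C)[C@@H](O[Si](C)(C)C(C)(C)C)C[C@@H]2O[C@@]2(C)CCOCc2ccc(OC)cc2)OC1=O | intermediate
24 | (5R)-3-(bromomethyl)-5-[(1Z,3S)-3-[(tert-butyldimethylsilyl)oxy]-4-[(2S,3S)-3-(2-hydroxyethyl)-3-methyloxiran-2-yl]-2-methylbut-1-en-1-yl]furan-2(5H)-one | BrCC1=C[C@@H](/C=C(/C)[C@@H](O[Si](C)(C)C(C)(C)C)C[C@@H]2O[C@@]2(C)CCO)OC1=O | intermediate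
25 | (5R)-3-(bromomethyl)-5-[(1Z,3S)-3-[(tert-butyldimethylsilyl)oxy]-2-methyl-4-[(2S,3S)-3-methyl-3-(2-oxoethyl)oxiran-2-yl]but-1-en-1-yl]furan-2(5H)-one | BrCC1=C[C@@H](/C=C(/C)[C@@H](O[Si](C)(C)C(C)(C)C)C[C@@H]2O[C@@]2(C)CC=O)OC1=O | intermediate
26 | {[(5R)-5-[(1Z,3S)-3-[(tert-butyldimethylsilyl)oxy]-2-methyl-4-[(2S,3S)-3-methyl-3-(2-oxoethyl)oxiran-2-yl]but-1-en-1-yl]-2-oxo-2,5-dihydrofuran-3-yl]methyl}chromium dichloride (trivalent chromium) | Cl[Cr](Cl)CC1=C[C@@H](/C=C(/C)[C@@H](O[Si](C)(C)C(C)(C)C)C[C@@H]2O[C@@]2(C)CC=O)OC1=O | intermediate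
27 | (1S,3S,4Z,6R,7R,8S,10S)-3-[(tert-butyldimethylsilyl)oxy]-1,10-epoxy-8-hydroxygermacra-4,11(13)-dien-12,6-olide | C=C1C(=O)O[C@@H]2/C=C(/C)[C@@H](O[Si](C)(C)C(C)(C)C)C[C@@H]3O[C@@]3(C)C[C@H](O)[C@@H]12 | intermediate
28 | 2-methylpropanoic acid (isobutyric acid) | CC(C)C(=O)O | starting material
29 | (1S,3S,4Z,6R,7R,8R,10S)-3-[(tert-butyldimethylsilyl)oxy]-1,10-epoxy-8-(2-methylpropanoyloxy)germacra-4,11(13)-dien-12,6-olide | C=C1C(=O)O[C@@H]2/C=C(/C)[C@@H](O[Si](C)(C)C(C)(C)C)C[C@@H]3O[C@@]3(C)C[C@@H](OC(=O)C(C)C)[C@@H]12 | intermediate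
30 | (1S,3S,4Z,6R,7R,8R,10S)-1,10-epoxy-3-hydroxy-8-(2-methylpropanoyloxy)germacra-4,11(13)-dien-12,6-olide (CNP0261225.3) | C=C1C(=O)O[C@@H]2/C=C(/C)[C@@H](O)C[C@@H]3O[C@@]3(C)C[C@@H](OC(=O)C(C)C)[C@@H]12 | target

## Step count and weak points

Total steps: 19. Longest linear sequence: 19 steps (1 → 30).

**Step 17 (ring closure).** The allylchromium may be protonated or may oligomerise. The epoxy aldehyde is fragile, and the freed 8-hydroxyl could translactonise. The facial course at C8 is a prediction from the chair model. The fallback stores the nucleophile as a boronate and closes the ring by a metal-free allylboration. It sets out from 24 and comes back at 27. Bromide 24 is borylated with bis(pinacolato)diboron and Pd2(dba)3 (THF, rt) to give the pinacol allylboronate alcohol F1. Buffered Dess–Martin oxidation gives the boronate aldehyde F2. F2 is warmed at 0.002 M in toluene (50 °C) and cyclises through the same chair transition state; aqueous work-up of the borate gives 27.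

**Step 18 (Mitsunobu at a hindered ring alcohol).** Elimination or no reaction is possible. The step is also wrong if step 17 gives the other C8 epimer. The fallback replaces SN2 inversion by oxidation, reagent-controlled reduction and acylation. It sets out from 27 and comes back at 29. Buffered Dess–Martin oxidation of 27 gives the 8-ketone F3. Reduction with (S)-Me-CBS oxazaborolidine and catecholborane (toluene, −78 °C) gives the 8R alcohol F4. Isobutyric anhydride with DMAP acylates F4 with retention to 29. F4 is also the alcohol that step 17 would give if the aldehyde chain sat pseudo-axial; it would then be acylated directly.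

**Step 4 (asymmetric alkynylation of an enolisable β,γ-unsaturated aldehyde).** Aldol reaction, olefin migration or low ee may intervene. The fallback takes C3 from the chiral pool. It sets out from 5 and comes back at 11. Alanate 5, made as in step 2, is treated with methyl (S)-oxirane-2-carboxylate instead of oxirane and opens it at CH2 to give the α-hydroxy ester F5. TBSCl with imidazole gives the silyl ether F6. One-pot i-Bu2AlH reduction (−78 °C) and Ohira–Bestmann homologation (dimethyl (1-diazo-2-oxopropyl)phosphonate, K2CO3, MeOH) gives the terminal alkyne F7. n-BuLi, then ClCO2Me, gives 11.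

## Further compounds

F1 | step 17 | (5R)-5-[(1Z,3S)-3-[(tert-butyldimethylsilyl)oxy]-4-[(2S,3S)-3-(2-hydroxyethyl)-3-methyloxiran-2-yl]-2-methylbut-1-en-1-yl]-3-[(4,4,5,5-tetramethyl-1,3,2-dioxaborolan-2-yl)methyl]furan-2(5H)-one | CC1(C)OB(CC2=C[C@@H](/C=C(/C)[C@@H](O[Si](C)(C)C(C)(C)C)C[C@@H]3O[C@@]3(C)CCO)OC2=O)OC1(C)C
F2 | step 17 | (5R)-5-[(1Z,3S)-3-[(tert-butyldimethylsilyl)oxy]-2-methyl-4-[(2S,3S)-3-methyl-3-(2-oxoethyl)oxiran-2-yl]but-1-en-1-yl]-3-[(4,4,5,5-tetramethyl-1,3,2-dioxaborolan-2-yl)methyl]furan-2(5H)-one | CC1(C)OB(CC2=C[C@@H](/C=C(/C)[C@@H](O[Si](C)(C)C(C)(C)C)C[C@@H]3O[C@@]3(C)CC=O)OC2=O)OC1(C)C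
F3 | step 18 | (1S,3S,4Z,6R,7S,10S)-3-[(tert-butyldimethylsilyl)oxy]-1,10-epoxy-8-oxogermacra-4,11(13)-dien-12,6-olide | C=C1C(=O)O[C@@H]2/C=C(/C)[C@@H](O[Si](C)(C)C(C)(C)C)C[C@@H]3O[C@@]3(C)CC(=O)[C@@H]12
F4 | step 18 | (1S,3S,4Z,6R,7R,8R,10S)-3-[(tert-butyldimethylsilyl)oxy]-1,10-epoxy-8-hydroxygermacra-4,11(13)-dien-12,6-olide | C=C1C(=O)O[C@@H]2/C=C(/C)[C@@H](O[Si](C)(C)C(C)(C)C)C[C@@H]3O[C@@]3(C)C[C@@H](O)[C@@H]12
F5 | step 4 | methyl (2S,4E)-2-hydroxy-7-[(4-methoxybenzyl)oxy]-5-methylhept-4-enoate | COC(=O)[C@@H](O)C/C=C(\C)CCOCc1ccc(OC)cc1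
F6 | step 4 | methyl (2S,4E)-2-[(tert-butyldimethylsilyl)oxy]-7-[(4-methoxybenzyl)oxy]-5-methylhept-4-enoate | COC(=O)[C@@H](O[Si](C)(C)C(C)(C)C)C/C=C(\C)CCOCc1ccc(OC)cc1
F7 | step 4 | tert-butyl{[(3S,5E)-8-[(4-methoxybenzyl)oxy]-6-methyloct-5-en-1-yn-3-yl]oxy}dimethylsilane | C#C[C@@H](O[Si](C)(C)C(C)(C)C)C/C=C(\C)CCOCc1ccc(OC)cc1
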